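The route rests on disconnecting the C8–OMe bond of ring A. This lets the flavone be assembled with the cheap phloroglucinol-type 5-hydroxy-7-methoxy pattern and oxygenated last. The key step exploits the unsubstituted C8–H of ring A, which lies para to the C5 hydroxyl, the most easily oxidised site once it is ionised. One electrolysis in methanol removes four electrons, makes both C8–O bonds and dearomatises ring A to the C8 dimethyl monoketal of the 5,8-quinone. Its precursor is 3'-benzyloxy-5-hydroxy-7,4',5'-trimethoxyflavone, reached by benzylation, Claisen–Schmidt condensation and iodine/DMSO cyclisation. Zinc then re-aromatises ring A with loss of one C8 methoxy group, and the benzyl group is removed over palladium.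

Key step: step 4

Remark: the target has no stereocentre, stereogenic axis or configurable double bond. It is achiral, its SMILES carries no stereodescriptor, and no enantioselective step is needed.

Remark on design: the 3'-oxygen is carried as a benzyl ether because a free guaiacol-type phenol on ring B would be oxidised before ring A. An ether also survives KOH, I2/DMSO, methoxide, the anode and zinc, and it leaves under neutral conditions.

Step 1
Reactants: 1 3-hydroxy-4,5-dimethoxybenzaldehyde; 2 benzyl bromide
Product: 3 3-(benzyloxy)-4,5-dimethoxybenzaldehyde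
Conditions: K2CO3 (1.5 equiv), DMF, 50 °C
Reagents that add atoms: benzyl bromide (2), BrCc1ccccc1
Why: Williamson ether synthesis, in which the phenol is the only acidic site of 1 and its phenolate displaces bromide from 2 by SN2 while the aldehyde and the methyl ethers stay untouched.

Step 2
Reactants: 3 3-(benzyloxy)-4,5-dimethoxybenzaldehyde; 4 1-(2,6-dihydroxy-4-methoxyphenyl)ethanone
Product: 5 (E)-3-[3-(benzyloxy)-4,5-dimethoxyphenyl]-1-(2,6-dihydroxy-4-methoxyphenyl)prop-2-en-1-one
Conditions: KOH (50% aq., excess), EtOH, N2, rt, 48–72 h; then ice, 2 M HCl to pH 5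
Reagents that add atoms: none
Why: Claisen–Schmidt condensation (crossed aldol addition, then E1cB dehydration), in which 3 cannot enolise, the methyl ketone of 4 is the only carbon acid, conjugation drives loss of water to the more stable E enone, and any closure to the isomeric flavanone 6 on acidification is harmless because 6 is the intermediate of step 3.

Step 3
Reactants: 5 (E)-3-[3-(benzyloxy)-4,5-dimethoxyphenyl]-1-(2,6-dihydroxy-4-methoxyphenyl)prop-2-en-1-one
Product: 7 2-[3-(benzyloxy)-4,5-dimethoxyphenyl]-5-hydroxy-7-methoxy-4H-chromen-4-one, via racemic flavanone 6 (not isolated)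
Conditions: I2 (10 mol %), DMSO, 120 °C
Reagents that add atoms: none
Why: Iodine/DMSO oxidative cyclisation of a 2'-hydroxychalcone, in which 6-endo-trig oxa-Michael addition gives 6, its racemic C2 centre is erased at once by C3 iodination and loss of HI (DMSO re-oxidises HI to iodine), and only one flavone can form because the two hydroxyls of 5 are related by symmetry, the spare one becoming the chelated C5–OH.

Step 4
Reactants: 7 2-[3-(benzyloxy)-4,5-dimethoxyphenyl]-5-hydroxy-7-methoxy-4H-chromen-4-one; 8 methanol
Product: 10 2-[3-(benzyloxy)-4,5-dimethoxyphenyl]-7,8,8-trimethoxy-4H-chromene-4,5(8H)-dione, via 8-methoxyflavone 9 (not isolated)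
Conditions: undivided cell, RVC anode, small-area Pt-wire cathode, constant current (ca. 5 mA cm−2) until 7 and 9 are consumed (theory 4 F mol−1), Et4NOTs (0.1 M), NaOMe (0.3 equiv), MeOH–THF 3:1 (ca. 0.02 M in 7), 0 °C; then AcOH (0.3 equiv), aqueous work-up, 10 used crude
Reagents that add atoms: methanol (8), CO
Why: Proposed new method: the C5 phenolate of 7 gives up two electrons at the carbon anode (phenoxyl radical, then a phenoxenium ion with its charge shared by C6, C8 and C4a), methanol adds at C8, and tautomerisation returns the aromatic 8-methoxyphenol 9. As a hydroquinone monoether, 9 is oxidised at a lower potential than 7, so it loses two further electrons at once, the cation now being localised at C8 by the lone pair of the new methoxy group, and a second methanol ends the sequence at the non-phenolic monoketal 10. The closest known reaction type is the anodic or iodine(III)-mediated conversion of para-unsubstituted phenols in methanol into 4,4-dimethoxycyclohexa-2,5-dienones, and the Elbs persulfate oxidation shows that oxidants attack 5-hydroxyflavones at C8; what is untested is the anodic variant on a hydrogen-bonded, acyl-deactivated 5-hydroxychromone. No ring is closed and no stereocentre arises, because C8 ends up with two identical methoxy groups. Chemoselectivity for ring A over the trialkoxy ring B and the benzylic CH2 is secured by ionising the phenol, which places its oxidation well below that of neutral aryl ethers so that a low constant current never reaches them; regioselectivity for para C8 over ortho C6 rests on the usual para preference of phenoxenium capture in the first stage and on the C8 methoxy group in the second. Keeping methoxide substoichiometric (cathodic hydrogen evolution returns the base that anodic proton release consumes), working at 0 °C and neutralising as soon as the charge has passed shield the doubly activated C4a=C8a bond of 10 from methoxide addition and pyrone opening.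

Step 5
Reactants: 10 2-[3-(benzyloxy)-4,5-dimethoxyphenyl]-7,8,8-trimethoxy-4H-chromene-4,5(8H)-dione
Product: 9 2-[3-(benzyloxy)-4,5-dimethoxyphenyl]-5-hydroxy-7,8-dimethoxy-4H-chromen-4-one (the transient compound of step 4, now isolated)
Conditions: activated Zn dust (5 equiv), AcOH (10 equiv), dry THF, 0 °C to rt, 30 min
Reagents that add atoms: none
Why: Reductive aromatisation of a quinone monoketal, a known reaction type, in which zinc transfers two electrons to the cross-conjugated dienone, the resulting C5 enolate expels one C8 methoxide in a vinylogous β-elimination, and ring A regains aromaticity as the chelated 5-hydroxy-8-methoxy pattern, while the benzyl ether, the methyl ethers and the pyrone are inert to zinc in dilute acetic acid at this temperature.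

Step 6
Reactants: 9 2-[3-(benzyloxy)-4,5-dimethoxyphenyl]-5-hydroxy-7,8-dimethoxy-4H-chromen-4-one
Product: 11 5-hydroxy-2-(3-hydroxy-4,5-dimethoxyphenyl)-7,8-dimethoxy-4H-chromen-4-one (5,3'-dihydroxy-7,8,4',5'-tetramethoxyflavone)
Conditions: H2 (1 atm), 10% Pd/C, EtOAc–EtOH 1:1, rt
Reagents that add atoms: none
Why: Catalytic hydrogenolysis of a benzyl aryl ether, which cleaves the benzylic C–O bond at atmospheric pressure under neutral conditions and so leaves the conjugated C2=C3 bond, the methyl ethers and the 5-hydroxy-7,8-dimethoxy pattern unchanged, with no acid present that could trigger a Wessely–Moser isomerisation.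

Compound list
1 | 3-hydroxy-4,5-dimethoxybenzaldehyde | O=Cc1cc(O)c(OC)c(OC)c1 | starting material
2 | benzyl bromide | BrCc1ccccc1 | starting material
3 | 3-(benzyloxy)-4,5-dimethoxybenzaldehyde | O=Cc1cc(OC)c(OC)c(OCc2ccccc2)c1 | intermediate
4 | 1-(2,6-dihydroxy-4-methoxyphenyl)ethanone | CC(=O)c1c(O)cc(OC)cc1O | starting material
5 | (E)-3-[3-(benzyloxy)-4,5-dimethoxyphenyl]-1-(2,6-dihydroxy-4-methoxyphenyl)prop-2-en-1-one | COc1cc(O)c(C(=O)/C=C/c2cc(OC)c(OC)c(OCc3ccccc3)c2)c(O)c1 | intermediate
6 | (±)-2-[3-(benzyloxy)-4,5-dimethoxyphenyl]-5-hydroxy-7-methoxychroman-4-one (racemic, not isolated) | COc1cc(O)c2c(c1)OC(c1cc(OC)c(OC)c(OCc3ccccc3)c1)CC2=O | intermediate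
7 | 2-[3-(benzyloxy)-4,5-dimethoxyphenyl]-5-hydroxy-7-methoxy-4H-chromen-4-one (3'-benzyloxy-5-hydroxy-7,4',5'-trimethoxyflavone) | COc1cc(O)c2c(=O)cc(-c3cc(OC)c(OC)c(OCc4ccccc4)c3)oc2c1 | intermediate
8 | methanol | CO | starting material
9 | 2-[3-(benzyloxy)-4,5-dimethoxyphenyl]-5-hydroxy-7,8-dimethoxy-4H-chromen-4-one | COc1cc(O)c2c(=O)cc(-c3cc(OC)c(OC)c(OCc4ccccc4)c3)oc2c1OC | intermediate
10 | 2-[3-(benzyloxy)-4,5-dimethoxyphenyl]-7,8,8-trimethoxy-4H-chromene-4,5(8H)-dione | COC1=CC(=O)C2=C(OC(=CC2=O)c2cc(OC)c(OC)c(OCc3ccccc3)c2)C1(OC)OC | intermediate
11 | 5,3'-dihydroxy-7,8,4',5'-tetramethoxyflavone (achiral) | COc1cc(-c2cc(=O)c3c(O)cc(OC)c(OC)c3o2)cc(O)c1OC | target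

Total step count: 6. Longest linear sequence: 6 steps (1 → 3 → 5 → 7 → 10 → 9 → 11).

Steps most likely to fail

1. Step 4 (bears the label).
- What may go wrong: phenoxyl radicals may couple and film the anode before the second electron is removed. Methanol may be captured at the ortho position. Base may open the pyrone ring once ring A is dearomatised. Cathodic re-reduction of the product would only waste charge.
- Fallback with known chemistry, from 7 back to 9: Elbs persulfate oxidation (K2S2O8, aq. KOH–pyridine, 0 °C to rt) should place a sulfate ester para to the C5 phenolate and give the potassium flavon-8-yl sulfate F1. Brief warming in dilute HCl containing Na2SO3 hydrolyses it to the 5,8-dihydroxyflavone F2. One equivalent of Me2SO4 with K2CO3 in acetone then methylates only the free 8-hydroxyl, the chelated 5-hydroxyl being unreactive, and delivers 9. Compound 10 and step 5 are bypassed.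

2. Step 2.
- What may go wrong: the doubly deprotonated ketone may enolise slowly, the aldol equilibrium may stall, and the electron-rich phenolates may suffer air oxidation over the long reaction time.
- Fallback, from 3 (together with 4) back to 7: the aldol logic is replaced by C-acylation. Pinnick oxidation of 3 (NaClO2, NaH2PO4, 2-methyl-2-butene, t-BuOH–H2O) gives 3-(benzyloxy)-4,5-dimethoxybenzoic acid F3. Oxalyl chloride with catalytic DMF in CH2Cl2 gives the acid chloride F4. The lithium polyanion of 4 (LiHMDS, 4.2 equiv, THF, −78 °C to rt) is acylated on carbon to the β-diketone F5. Catalytic p-TsOH in refluxing toluene cyclodehydrates this to 7. The diketone already has the flavone oxidation level, so steps 2 and 3 and compounds 5 and 6 are bypassed.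

3. Step 5.
- What may go wrong: acid-promoted hydrolysis of the ketal may run ahead of electron transfer, which would cost the C8 methyl group, or the pyrone may be over-reduced.
- Fallback, from 10 back to 9: the hydrolysis is accepted and driven to completion (1 M HCl–THF, rt) to give the flavone-5,8-quinone F6. Shaking with aqueous Na2S2O4 in EtOAc reduces it to the 5,8-dihydroxyflavone F2, the same compound as in the fallback to step 4. Selective 8-O-methylation (Me2SO4, 1 equiv, K2CO3, acetone) returns 9.

Further compounds
F1 | step 4 | potassium 2-[3-(benzyloxy)-4,5-dimethoxyphenyl]-5-hydroxy-7-methoxy-4-oxo-4H-chromen-8-yl sulfate | COc1cc(O)c2c(=O)cc(-c3cc(OC)c(OC)c(OCc4ccccc4)c3)oc2c1OS(=O)(=O)[O-].[K+]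
F2 | step 4 | 2-[3-(benzyloxy)-4,5-dimethoxyphenyl]-5,8-dihydroxy-7-methoxy-4H-chromen-4-one | COc1cc(O)c2c(=O)cc(-c3cc(OC)c(OC)c(OCc4ccccc4)c3)oc2c1O
F3 | step 2 | 3-(benzyloxy)-4,5-dimethoxybenzoic acid | COc1cc(C(=O)O)cc(OCc2ccccc2)c1OC
F4 | step 2 | 3-(benzyloxy)-4,5-dimethoxybenzoyl chloride | COc1cc(C(=O)Cl)cc(OCc2ccccc2)c1OC
F5 | step 2 | 1-[3-(benzyloxy)-4,5-dimethoxyphenyl]-3-(2,6-dihydroxy-4-methoxyphenyl)propane-1,3-dione | COc1cc(O)c(C(=O)CC(=O)c2cc(OC)c(OC)c(OCc3ccccc3)c2)c(O)c1
F6 | step 5 | 2-[3-(benzyloxy)-4,5-dimethoxyphenyl]-7-methoxy-4H-chromene-4,5,8-trione | COC1=CC(=O)C2=C(OC(=CC2=O)c2cc(OC)c(OC)c(OCc3ccccc3)c2)C1=O
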